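The coupling partner is the charge I have to decide on before the next run: do I keep it as it stands and change the temperature, or charge more of it?

in all of them: substrate 20 mM

|  | coupling partner | free catalyst | temperature | remark | time |
|---|---|---|---|---|---|
| east | 24 mM | 22 µM | 25 °C | run made earlier |  |
| Wednesday's | 24.0 mM | 15 µM | 25 °C |  | 25 min |
| Saturday's | 24.0 mM | 15 µM | 55 °C |  | 25 min |
| Tuesday's | 24.0 mM | 15 µM | 85 °C |  | 25 min |
| Friday's | 24.0 mM | 15 µM |  | at 85 °C until 8.0 min, from then on at 25 °C | 25 min |

east run (percent of the substrate charged)

| time / min | target / % | substrate / % |
|---|---|---|
| 0.417 | 1.8 | 98.7 |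
| 1.00 | 4.1 | 95.7 |
| 2.00 | 8.2 | 92.2 |
| 5.00 | 18.4 | 80.0 |

(standard deviation of a reading: 0.5 percentage points)

- the earlier runs do not show what temperature does; that part of a forecast is a guess
- no earlier run changes the charge of free catalyst; that part of a forecast is a guess

1. which flask leads in amount of target, in percent of the substrate charged ("all alike" within 1.5 percentage points) (Wednesday's / Saturday's / Tuesday's / Friday's / all alike)
2. how much target is there at the end, in percent of the substrate charged: Wednesday's
3. how much target is there at the end, in percent of the substrate charged: Saturday's
4. how much target is there at the end, in percent of the substrate charged: Tuesday's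
5. how much target is there at the end, in percent of the substrate charged: Friday's

The east run says little about this. At 5.00 min it reads 18.4 % target and 80.0 % substrate, a gap of 1.6 percentage points against a scatter of 0.5 points per reading, and the partner isn't read at all. So I reckon from the charge. The partner charged beyond one per substrate, counted as a fraction of the substrate charge with the even charge as zero, is 20.0 %; I call this the spare partner. Each substrate turned into target costs one partner, so any further use of partner is paid from the spare. Once that use passes the spare, the partner becomes the limiting reagent, and when the partner is used up the excess stands as substrate left unturned. Suppose heat makes partner add a second time onto target. If that takes up exactly the spare and the substrate is turned over, target stands at 80.0 %. So I keep the charge and let the temperature flasks show how much of the spare gets used.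

The forecast puts Saturday's first, with 46 % for Wednesday's, 85 % for Saturday's, 65 % for Tuesday's and 72 % for Friday's, and it argues: “Friday's gets the fast start, then cooling preserves the product and any surviving catalyst”. Its Saturday's figure stands above my line.

The flasks give 53.4 % for Wednesday's, 78.9 % for Saturday's, beside my 80.0 %, then 45.4 % for Tuesday's and 46.0 % for Friday's, so Saturday's leads.

    substrate + free catalyst → catalyst intermediate A (k = 5540 L mol⁻¹ min⁻¹, Ea = 47.0 kJ mol⁻¹)
    catalyst intermediate B → free catalyst + target (k = 66.4 min⁻¹, Ea = 74.0 kJ mol⁻¹)
    coupling partner + catalyst intermediate A ⇌ catalyst intermediate B (K = 236 L mol⁻¹, k = 69300 L mol⁻¹ min⁻¹, Ea = 37.0 kJ mol⁻¹, ΔH = −64.0 kJ mol⁻¹)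
    coupling partner + target → over-reaction product (k = 0.305 L mol⁻¹ min⁻¹, Ea = 68.0 kJ mol⁻¹)
    (constants at 25 °C)

The main reason for Tuesday's shortfall is the step from coupling partner + target to over-reaction product: without it that flask ends at 100 % target instead of 45.4 %. Tuesday's over-reaction product reaches 37.3 %, which passes the spare by 17 points, and with 0 % of the partner left, the substrate left is 17 %. Saturday's recipe cut to 9.6 mM of partner starts with a spare of −52.0 %. Its 2.82 % of over-reaction product then gives 54.8 % by the same subtraction, and with 0.036 % of its partner left, that flask holds 55 % of its substrate.

The numbers in the tables are simulated for substances that don't exist; the scatter is artificial.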